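**Plan**

Ring atoms are called O1, C2 (C=O), C-α (bears CH3), C-β (bears CO2H) and C-γ (bears the 14-oxopentadecyl chain).

1. Retrosynthesis: the CO2H on C-β is traced back to a phenyl group and the CH3 on C-α to an enolate methylation. The lactone is then cut at O1–C-γ and at C-α–C-β, giving an (E)-vinyl sulfoxide and dichloroketene. The vinyl sulfoxide is cut at C-γ–CH2 (alkylation) and at S–C (sulfinate ester).
2. Enabling feature: the C-β=C-γ alkene carries the sulfinyl S–O on C-γ. O-acylation by Cl2C=C=O gives the six-atom array C-β=C-γ–S–O–C(O−)=CCl2. Its [3,3] shift makes C-α–C-β and leaves C-γ as a thionium carbon, which the new carboxylate oxygen captures to close ring O1–C2–C-α–C-β–C-γ.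
3. Forward order: the chain iodide (steps 1–2) and the styryl sulfoxide (step 3) are joined at C-γ (step 4), and the lactone ring is formed (step 5). The helpers are then removed: two Cl and S-tolyl (step 6), methyl on and dioxolane off (step 7), phenyl to CO2H (step 8).
4. Stereochemistry: sulfur chirality from menthyl sulfinate is transferred to C-β in the cyclic shift. C-γ is set by hydrogen delivery anti to phenyl (chain cis to phenyl). C-α is set by methylation anti to phenyl and chain.

Key step: step 5

Assumption (remark on the chemistry): in the sulfonium shift of step 5 the p-tolyl group is taken to sit pseudo-equatorial, anti to the C=C bond, as in the parent 1-alkenyl sulfoxide series; the (R)-sulfoxide is chosen on that basis.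

**Route**

Step 1
Reactants: 1 2-(2-bromoethyl)-2-methyl-1,3-dioxolane; 2 1,11-dibromoundecane
Product: 4 2-(13-bromotridecyl)-2-methyl-1,3-dioxolane, via Grignard reagent 3 (not isolated)
Conditions: Mg, THF, 25 °C; then 2 (3 equiv), Li2CuCl4 (3 mol %), THF, −10 → 20 °C
Reagents that add atoms: none
Why: Copper-catalysed sp3–sp3 Grignard cross-coupling tolerates the dioxolane, and the excess of dibromide 2 should hold the reaction at mono-substitution.

Step 2
Reactants: 4 2-(13-bromotridecyl)-2-methyl-1,3-dioxolane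
Product: 5 2-(13-iodotridecyl)-2-methyl-1,3-dioxolane
Conditions: NaI, acetone, reflux
Reagents that add atoms: sodium iodide, [Na+].[I-]
Why: Finkelstein exchange, driven by precipitation of NaBr, should give the more reactive iodide needed for the alkylation in step 4.

Step 3
Reactants: 6 (E)-(2-bromoethenyl)benzene; 7 (1R,2S,5R)-menthyl (S)-4-methylbenzenesulfinate
Product: 9 1-methyl-4-{(R)-[(E)-2-phenylethenyl]sulfinyl}benzene, via styrylmagnesium bromide 8 (not isolated)
Conditions: Mg, THF, 40 °C; then added to 7, toluene/THF, −40 → 0 °C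
Reagents that add atoms: none
Why: In the Andersen sulfoxide synthesis the Grignard reagent displaces mentholate at sulfur with inversion, so the (S)-sulfinate should give the (R)-sulfoxide with the E geometry retained (crystallisation removes any Z isomer).

Step 4
Reactants: 9 1-methyl-4-{(R)-[(E)-2-phenylethenyl]sulfinyl}benzene; 5 2-(13-iodotridecyl)-2-methyl-1,3-dioxolane
Product: 11 2-methyl-2-[(14E)-14-[(R)-(4-methylphenyl)sulfinyl]-15-phenylpentadec-14-en-1-yl]-1,3-dioxolane, via α-lithiovinyl sulfoxide 10 (not isolated)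
Conditions: LiN(iPr)2, THF, −78 °C; then 5, DMPU, −78 → −30 °C
Reagents that add atoms: none
Why: The sulfinyl group acidifies the adjacent vinylic C–H, and the α-sulfinyl vinyllithium should be alkylated by the primary iodide with retention of alkene geometry (sulfur trans to phenyl) and without touching the sulfur stereocentre.

Step 5
Reactants: 11 2-methyl-2-[(14E)-14-[(R)-(4-methylphenyl)sulfinyl]-15-phenylpentadec-14-en-1-yl]-1,3-dioxolane
Product: 14 (4R,5R)-3,3-dichloro-5-[13-(2-methyl-1,3-dioxolan-2-yl)tridecyl]-5-[(4-methylphenyl)sulfanyl]-4-phenyloxolan-2-one, via acyloxysulfonium enolate 12 (not isolated), via thionium carboxylate 13 (not isolated)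
Conditions: Cl3CCOCl (2.5 equiv), Zn(Cu) couple, THF, −40 → 0 °C
Reagents that add atoms: trichloroacetyl chloride, ClC(Cl)(Cl)C(Cl)=O
Why: Zinc dechlorination of Cl3CCOCl gives dichloroketene, which acylates the nucleophilic sulfinyl oxygen of 11 to give enolate 12, where C-β=C-γ–S–O–C(O−)=CCl2 is a 1,5-diene-type array; a charge-accelerated [3,3]-sigmatropic shift through a six-membered chair transition state forms C-α–C-β, breaks S–O and leaves thionium carboxylate 13. The carboxylate oxygen then adds to the thionium carbon C-γ (5-exo-trig closure of ring O1–C2–C-α–C-β–C-γ), so both ring bonds arise in one operation. The closest known reaction type is the lactonisation of 1-alkenyl aryl sulfoxides with dichloroketene, a sulfonium-Claisen shift followed by additive-Pummerer ring closure, known for acyclic and 1-cycloalkenyl sulfoxides. C-β is set by chirality transfer from sulfur: with p-tolyl pseudo-equatorial the (R)-sulfinyl oxygen lies over one face of the (E)-alkene and delivers the enolate carbon to that face (4R); C-γ is set by suprafacial collapse of the ion pair on the same face, leaving the chain cis to phenyl (5R), and is re-made in step 6. The step needs chemoselective attack of the ketene at sulfinyl oxygen rather than at the dioxolane (low temperature, slow ketene generation) and reaction through one sulfonium rotamer; the E geometry, with sulfur cis to the vinylic hydrogen, keeps allylic strain out of that rotamer.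

Step 6
Reactants: 14 (4R,5R)-3,3-dichloro-5-[13-(2-methyl-1,3-dioxolan-2-yl)tridecyl]-5-[(4-methylphenyl)sulfanyl]-4-phenyloxolan-2-one
Product: 15 (4R,5S)-5-[13-(2-methyl-1,3-dioxolan-2-yl)tridecyl]-4-phenyloxolan-2-one
Conditions: Bu3SnH (3.5 equiv), AIBN (cat.), benzene, 80 °C
Reagents that add atoms: none
Why: In this radical chain reduction Bu3Sn• removes both chlorines α to the carbonyl and cleaves the O,S-acetal C–S bond, and the planar C-γ radical should take hydrogen from the stannane on the face anti to the adjacent phenyl group, which places the chain cis to phenyl.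

Step 7
Reactants: 15 (4R,5S)-5-[13-(2-methyl-1,3-dioxolan-2-yl)tridecyl]-4-phenyloxolan-2-one
Product: 18 (3S,4R,5S)-3-methyl-5-(14-oxopentadecyl)-4-phenyloxolan-2-one, via lithium enolate 16 (not isolated), via methylated ketal lactone 17 (not isolated)
Conditions: LiN(iPr)2, THF, −78 °C; MeI, −78 → −40 °C; then 1 M HCl, THF, 20 °C
Reagents that add atoms: iodomethane, CI; water, O
Why: Kinetic enolate alkylation should occur on the ring face opposite the cis-disposed phenyl and alkyl groups, giving the methyl trans to phenyl (3S), and the dilute acid then hydrolyses the dioxolane without affecting the lactone or the non-acidic benzylic centre.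

Step 8
Reactants: 18 (3S,4R,5S)-3-methyl-5-(14-oxopentadecyl)-4-phenyloxolan-2-one
Product: 19 (2S,3S,4S)-4-methyl-5-oxo-2-(14-oxopentadecyl)oxolane-3-carboxylic acid
Conditions: RuCl3·xH2O (5 mol %), H5IO6 (15 equiv), CCl4/MeCN/H2O, 20 °C
Reagents that add atoms: orthoperiodic acid, OI(=O)(O)(O)(O)O; water, O
Why: RuO4 generated catalytically from RuCl3 and periodic acid should degrade the phenyl ring to a carboxyl group in an acidic, non-epimerising medium, leaving the attached stereocentre, the ketone, the lactone and the alkyl chain untouched.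

**Compound list**

1 | 2-(2-bromoethyl)-2-methyl-1,3-dioxolane | CC1(CCBr)OCCO1 | starting material
2 | 1,11-dibromoundecane | BrCCCCCCCCCCCBr | starting material
3 | [2-(2-methyl-1,3-dioxolan-2-yl)ethyl]magnesium bromide | CC1(CC[Mg]Br)OCCO1 | intermediate
4 | 2-(13-bromotridecyl)-2-methyl-1,3-dioxolane | CC1(CCCCCCCCCCCCCBr)OCCO1 | intermediate
5 | 2-(13-iodotridecyl)-2-methyl-1,3-dioxolane | CC1(CCCCCCCCCCCCCI)OCCO1 | intermediate
6 | (E)-(2-bromoethenyl)benzene | Br/C=C/c1ccccc1 | starting material
7 | (1R,2S,5R)-menthyl (S)-4-methylbenzenesulfinate | Cc1ccc(cc1)[S@@](=O)O[C@@H]1C[C@H](C)CC[C@H]1C(C)C | starting material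
8 | [(E)-2-phenylethenyl]magnesium bromide | Br[Mg]/C=C/c1ccccc1 | intermediate
9 | 1-methyl-4-{(R)-[(E)-2-phenylethenyl]sulfinyl}benzene | Cc1ccc(cc1)[S@](=O)/C=C/c1ccccc1 | intermediate
10 | {(E)-1-[(R)-(4-methylphenyl)sulfinyl]-2-phenylethenyl}lithium | Cc1ccc(cc1)[S@](=O)/C([Li])=C/c1ccccc1 | intermediate
11 | 2-methyl-2-[(14E)-14-[(R)-(4-methylphenyl)sulfinyl]-15-phenylpentadec-14-en-1-yl]-1,3-dioxolane | Cc1ccc(cc1)[S@](=O)/C(CCCCCCCCCCCCCC2(C)OCCO2)=C/c1ccccc1 | intermediate
12 | (2,2-dichloro-1-oxidoethenyl)oxysulfonium zwitterion formed from 11 (sulfur configuration unchanged, E alkene) | Cc1ccc(cc1)[S@+](OC([O-])=C(Cl)Cl)/C(CCCCCCCCCCCCCC2(C)OCCO2)=C/c1ccccc1 | intermediate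
13 | (3R)-2,2-dichloro-4-[(4-methylphenyl)sulfaniumylidene]-17-(2-methyl-1,3-dioxolan-2-yl)-3-phenylheptadecanoate | Cc1ccc(cc1)[S+]=C(CCCCCCCCCCCCCC2(C)OCCO2)[C@@H](c1ccccc1)C(Cl)(Cl)C([O-])=O | intermediate
14 | (4R,5R)-3,3-dichloro-5-[13-(2-methyl-1,3-dioxolan-2-yl)tridecyl]-5-[(4-methylphenyl)sulfanyl]-4-phenyloxolan-2-one | CC1(CCCCCCCCCCCCC[C@]2(Sc3ccc(C)cc3)OC(=O)C(Cl)(Cl)[C@@H]2c4ccccc4)OCCO1 | intermediate
15 | (4R,5S)-5-[13-(2-methyl-1,3-dioxolan-2-yl)tridecyl]-4-phenyloxolan-2-one | CC1(CCCCCCCCCCCCC[C@@H]2OC(=O)C[C@@H]2c3ccccc3)OCCO1 | intermediate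
16 | lithium enolate (4,5-dihydrofuran-2-olate) of 15 | CC1(CCCCCCCCCCCCC[C@@H]2OC(O[Li])=C[C@@H]2c3ccccc3)OCCO1 | intermediate
17 | (3S,4R,5S)-3-methyl-5-[13-(2-methyl-1,3-dioxolan-2-yl)tridecyl]-4-phenyloxolan-2-one | CC1(CCCCCCCCCCCCC[C@@H]2OC(=O)[C@@H](C)[C@@H]2c3ccccc3)OCCO1 | intermediate
18 | (3S,4R,5S)-3-methyl-5-(14-oxopentadecyl)-4-phenyloxolan-2-one | CC(=O)CCCCCCCCCCCCC[C@@H]1OC(=O)[C@@H](C)[C@@H]1c1ccccc1 | intermediate
19 | (2S,3S,4S)-4-methyl-5-oxo-2-(14-oxopentadecyl)oxolane-3-carboxylic acid | CC(=O)CCCCCCCCCCCCC[C@@H]1OC(=O)[C@@H](C)[C@@H]1C(=O)O | target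

**Step count**

Total steps: 8. Longest linear sequence: 7 steps (steps 1, 2, 4, 5, 6, 7, 8).

**Steps most likely to fail**

Step 5. What may go wrong: the transfer of chirality from sulfur may be eroded or reversed, because the C-γ alkyl group eclipses the pseudo-equatorial tolyl group in the reacting sulfonium rotamer; the dioxolane may also be partly opened by ZnCl2 and the acyl chloride. The fallback builds the cis lactone without sulfur; it sets out from 4 and 6 and comes back at 15. Bromide 4 is converted (Mg, THF) into [13-(2-methyl-1,3-dioxolan-2-yl)tridecyl]magnesium bromide F1 and coupled with 6 under Fe(acac)3 catalysis (THF/NMP, 0 °C, E geometry retained) to give 2-methyl-2-[(14E)-15-phenylpentadec-14-en-1-yl]-1,3-dioxolane F2. Shi epoxidation with the L-fructose-derived ketone catalyst (KHSO5, K2CO3, MeCN/dimethoxymethane/buffer, 0 °C) should give 2-methyl-2-{13-[(2S,3S)-3-phenyloxiran-2-yl]tridecyl}-1,3-dioxolane F3. Sodium diethyl malonate (EtOH, reflux) should open the epoxide at the benzylic carbon with inversion to diethyl 2-[(1R,2S)-2-hydroxy-15-(2-methyl-1,3-dioxolan-2-yl)-1-phenylpentadecyl]propanedioate F4. This closes in the flask to ethyl (4R,5S)-5-[13-(2-methyl-1,3-dioxolan-2-yl)tridecyl]-2-oxo-4-phenyloxolane-3-carboxylate F5 (a trans epoxide gives the 4,5-cis lactone). Krapcho dealkoxycarbonylation (LiCl, wet DMSO, 150 °C) then returns 15.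

Step 6. What may go wrong: insufficient facial bias in hydrogen-atom transfer to the C-γ radical, so that the chain ends trans to phenyl. The fallback corrects C-γ by an SN2 lactonisation; it sets out from 14 and comes back at 15. The reduction is run as in step 6 and the trans epimer (4R,5R)-5-[13-(2-methyl-1,3-dioxolan-2-yl)tridecyl]-4-phenyloxolan-2-one F6 is separated. It is saponified (LiOH, THF/H2O, then cold acidification to pH 5) to (3R,4R)-4-hydroxy-17-(2-methyl-1,3-dioxolan-2-yl)-3-phenylheptadecanoic acid F7. Closure under Mitsunobu conditions (PPh3, DIAD, THF, 0 °C) then lets the carboxylate displace the activated hydroxyl with inversion at C-γ to give 15.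

Step 4. What may go wrong: slow substitution of the unactivated primary iodide by the α-sulfinyl vinyllithium, with competing decomposition or geometrical isomerisation of the anion. The fallback joins the chain by cross-coupling; it sets out from 9 and 1 and comes back at 11. Anion 10, generated from 9 as in step 4, is quenched with I2 to give 1-{(S)-[(Z)-1-iodo-2-phenylethenyl]sulfinyl}-4-methylbenzene F8 (same spatial arrangement at sulfur and alkene; the descriptors change with the iodine). Separately, Grignard reagent 3 (from 1) is coupled with commercial 11-bromoundec-1-ene (Li2CuCl4 cat., THF) to give 2-methyl-2-(tridec-12-en-1-yl)-1,3-dioxolane F9. Hydroboration with 9-BBN-H (THF) gives 9-[13-(2-methyl-1,3-dioxolan-2-yl)tridecyl]-9-borabicyclo[3.3.1]nonane F10. B-alkyl Suzuki–Miyaura coupling of F10 with F8 (Pd(dppf)Cl2, Cs2CO3, DMF/THF/H2O, 50 °C) should proceed with retention of alkene geometry and give 11.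

**Further compounds**

F1 | step 5 | [13-(2-methyl-1,3-dioxolan-2-yl)tridecyl]magnesium bromide | CC1(CCCCCCCCCCCCC[Mg]Br)OCCO1
F2 | step 5 | 2-methyl-2-[(14E)-15-phenylpentadec-14-en-1-yl]-1,3-dioxolane | CC1(CCCCCCCCCCCCC/C=C/c2ccccc2)OCCO1
F3 | step 5 | 2-methyl-2-{13-[(2S,3S)-3-phenyloxiran-2-yl]tridecyl}-1,3-dioxolane | CC1(CCCCCCCCCCCCC[C@@H]2O[C@H]2c3ccccc3)OCCO1
F4 | step 5 | diethyl 2-[(1R,2S)-2-hydroxy-15-(2-methyl-1,3-dioxolan-2-yl)-1-phenylpentadecyl]propanedioate | CCOC(=O)C(C(=O)OCC)[C@H](c1ccccc1)[C@@H](O)CCCCCCCCCCCCCC2(C)OCCO2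
F5 | step 5 | ethyl (4R,5S)-5-[13-(2-methyl-1,3-dioxolan-2-yl)tridecyl]-2-oxo-4-phenyloxolane-3-carboxylate | CC1(CCCCCCCCCCCCC[C@@H]2OC(=O)C(C(=O)OCC)[C@@H]2c3ccccc3)OCCO1
F6 | step 6 | (4R,5R)-5-[13-(2-methyl-1,3-dioxolan-2-yl)tridecyl]-4-phenyloxolan-2-one | CC1(CCCCCCCCCCCCC[C@H]2OC(=O)C[C@@H]2c3ccccc3)OCCO1
F7 | step 6 | (3R,4R)-4-hydroxy-17-(2-methyl-1,3-dioxolan-2-yl)-3-phenylheptadecanoic acid | CC1(CCCCCCCCCCCCC[C@@H](O)[C@H](CC(=O)O)c2ccccc2)OCCO1
F8 | step 4 | 1-{(S)-[(Z)-1-iodo-2-phenylethenyl]sulfinyl}-4-methylbenzene | Cc1ccc(cc1)[S@](=O)/C(I)=C/c1ccccc1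
F9 | step 4 | 2-methyl-2-(tridec-12-en-1-yl)-1,3-dioxolane | CC1(CCCCCCCCCCCC=C)OCCO1
F10 | step 4 | 9-[13-(2-methyl-1,3-dioxolan-2-yl)tridecyl]-9-borabicyclo[3.3.1]nonane | CC1(CCCCCCCCCCCCCB2C3CCCC2CCC3)OCCO1
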